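**Plan**
Numbering: the carbocycle is C1 (quaternary, CH3 and pyrone), C2=C3(CH3)–C4=C5(CH3) and C6 (CH); the side chain is C7(CH3)=C8H–C9(=O)CH3. Enabling feature: the pyrone carbon on C1 and C7 on C6 are cis on neighbouring ring atoms. If C6–C7 is cut and C4=C5 is moved to C5=C6, the ring becomes a mirror-symmetric 1,3,5-trimethylcyclohexa-2,5-diene. A C1 carboxyl can therefore hold C7 as an ester through the oxygenated C7 methyl.
Cuts, in retrosynthetic order: the C9 ketal; the pyrone O–CH3; the pyrone ring O–C(=O) bond; the bond from the C1-bound carbonyl carbon to the propionate carbon; one C–H of the C7 methyl (back to the allylic C–O of a δ-lactone); C6–C7; the ester C–O; C1–CH3.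
Forward: the carbocycle comes from 3,5-dimethylbenzoic acid by Birch reductive methylation, and the iodoalkenyl arm comes from but-3-yn-2-one. Esterification joins them, the Heck reaction closes the temporary lactone ring, and hydrogenolysis opens it again. The pyrone ring is built last from the C1 aldehyde and methyl 2-methyl-3-oxopentanoate.
Stereochemistry: C1 and C6 are set together in the Heck step, cis by the tether and in the absolute sense by BINAP choosing one enantiotopic alkene. The C7=C8 geometry comes from a syn hydrostannation and is carried through unchanged.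

Key step: step 6

Assumption: the sense of induction of BINAP on this ester-tethered diene cannot be predicted with confidence, so the enantiomer of the ligand is chosen to furnish the (1S,6S) series.

**Route**

Step 1
Reactants: 1 3,5-dimethylbenzoic acid
Product: 3 1,3,5-trimethylcyclohexa-2,5-diene-1-carboxylic acid, via dilithium dienediolate 2 (not isolated)
Conditions: Li, NH3(l)/THF, −78 °C; MeI, −78 °C to rt; aq. HCl
Reagents that add atoms: iodomethane CI; lithium [Li] (lithium in 2 only)
Why: Birch reductive alkylation, in which the benzoate is reduced to the 1,4-dihydro dienediolate and methylated at C1, leaves both ring methyls on the two alkenes and so gives an achiral acid with a mirror plane through C1 and C4.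

Step 2
Reactants: 4 but-3-yn-2-one
Product: 5 2-ethynyl-2-methyl-1,3-dioxolane
Conditions: Me3SiOCH2CH2OSiMe3, Me3SiOTf (cat.), CH2Cl2, −78 to −20 °C
Reagents that add atoms: 1,2-bis(trimethylsilyloxy)ethane C[Si](C)(C)OCCO[Si](C)(C)C
Why: Ketalisation by silyl transfer runs aprotically at low temperature, so the carbonyl group is masked without conjugate addition of free glycol to the ynone.

Step 3
Reactants: 5 2-ethynyl-2-methyl-1,3-dioxolane
Product: 7 3-(2-methyl-1,3-dioxolan-2-yl)prop-2-yn-1-ol, via lithium acetylide 6 (not isolated)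
Conditions: n-BuLi, THF, −78 °C; (CH2O)n, −78 °C to rt; H2O
Reagents that add atoms: formaldehyde (as paraformaldehyde) C=O; n-butyllithium [Li]CCCC (lithium in 6 only)
Why: Addition of a lithium acetylide to formaldehyde is the standard hydroxymethylation of a terminal alkyne, and the ketal is inert to the base.

Step 4
Reactants: 7 3-(2-methyl-1,3-dioxolan-2-yl)prop-2-yn-1-ol
Product: 9 (E)-2-iodo-3-(2-methyl-1,3-dioxolan-2-yl)prop-2-en-1-ol, via alkenylstannane 8 (not isolated)
Conditions: PdCl2(PPh3)2 (2 mol %), Bu3SnH, THF, 0 °C to rt; then I2, 0 °C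
Reagents that add atoms: iodine II; tributyltin hydride CCCC[SnH](CCCC)CCCC (tin in 8 only)
Why: Palladium-catalysed hydrostannation adds H and Sn syn, with tin expected on the alkyne carbon next to the carbinol and away from the quaternary ketal carbon, and iododestannylation proceeds with retention, so CH2OH and the ketal carbon end up cis as the later C7=C8 geometry requires.

Step 5
Reactants: 3 1,3,5-trimethylcyclohexa-2,5-diene-1-carboxylic acid; 9 (E)-2-iodo-3-(2-methyl-1,3-dioxolan-2-yl)prop-2-en-1-ol
Product: 10 (E)-2-iodo-3-(2-methyl-1,3-dioxolan-2-yl)allyl 1,3,5-trimethylcyclohexa-2,5-diene-1-carboxylate (achiral)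
Conditions: DCC, DMAP (cat.), CH2Cl2, 0 °C to rt
Reagents that add atoms: none
Why: Steglich esterification is well established for 1-alkylcyclohexa-2,5-diene-1-carboxylic acids with primary alcohols, and its mildly basic medium spares the ketal, the alkenyl iodide and the skipped diene.

Step 6
Reactants: 10 (E)-2-iodo-3-(2-methyl-1,3-dioxolan-2-yl)allyl 1,3,5-trimethylcyclohexa-2,5-diene-1-carboxylate
Product: 11 (4Z,4aS,8aS)-5,7,8a-trimethyl-4-[(2-methyl-1,3-dioxolan-2-yl)methylidene]-3,4,4a,8a-tetrahydro-1H-isochromen-1-one (cis-fused lactone; C8a = C1 and C4a = C6 of the route numbering)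
Conditions: Pd(OAc)2 (10 mol %), BINAP (22 mol %, as whichever enantiomer delivers the (4aS,8aS)-lactone), Ag3PO4 (2 equiv), NMP, 80 °C, dark
Reagents that add atoms: none
Why: Zerovalent palladium formed from Pd(OAc)2 and BINAP inserts into the C7–I bond with retention of geometry, Ag3PO4 removes iodide so that a cationic, still chelated alkenylpalladium binds one ring alkene, syn migratory insertion joins C7 to C6 and puts palladium on C5, and syn β-hydride elimination of the C4 hydrogen on the same face releases the C2=C3–C4=C5 diene. The closest known reaction type is the enantioselective intramolecular Heck desymmetrisation of cyclohexa-2,5-dienes that carry an alkenyl halide on a chain from the quaternary carbon, which gives cis-fused bicyclic 1,3-dienes. The one new ring, the δ-lactone C1–C(=O)–O–CH2–C7–C6, closes in the 6-exo-trig mode. C6 is fixed relative to C1 by the three-atom tether, which can bring C7 only to the ring face that bears the carboxyl (cis fusion) and leaves H6 anti to palladium so that C6 cannot be lost again, while the absolute configuration of C1 and C6 together follows from which enantiotopic alkene (C2=C3 or C5=C6) the chiral diphosphine pocket accepts. The step needs three selectivities: group selection, which the ligand supplies; attack at C6 rather than C5, which the tether length secures (6-exo against 7-endo); and elimination toward C4 rather than the C5 methyl, which conjugation favours, with hydridopalladium re-addition able to convert any exocyclic isomer to the diene. The unreactive s-trans ester rotamer and the methyl-bearing alkene are countered by the cationic pathway, by the polar solvent that lowers the penalty of the more polar s-cis rotamer, by the quaternary C1 and by the temperature, and insertion into C–I is far faster than ionisation of the pivalate-like allylic ester.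

Step 7
Reactants: 11 cis-fused alkylidene lactone
Product: 13 (1S,6S)-1,3,5-trimethyl-6-[(E)-1-(2-methyl-1,3-dioxolan-2-yl)prop-1-en-2-yl]cyclohexa-2,4-diene-1-carboxylic acid, via phenylsilyl ester 12 (not isolated)
Conditions: Pd(PPh3)4 (5 mol %), PhSiH3 (2 equiv), CH2Cl2, rt; then H2O
Reagents that add atoms: phenylsilane [SiH3]c1ccccc1 (silicon in 12 only)
Why: This is a palladium-catalysed hydrogenolysis of an allylic ester (Tsuji–Trost ionisation, then hydride transfer from the silane) in which the γ-alkylidene-δ-valerolactone is its own allylic carboxylate, hydride should go to the open CH2 terminus rather than to C8 beside the quaternary ketal carbon, and the geometry should hold because syn/anti exchange would need palladium σ-bound at that hindered C8.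

Step 8
Reactants: 13 dienyl carboxylic acid
Product: 14 {(1S,6S)-1,3,5-trimethyl-6-[(E)-1-(2-methyl-1,3-dioxolan-2-yl)prop-1-en-2-yl]cyclohexa-2,4-dien-1-yl}methanol
Conditions: LiAlH4, THF, 0 °C to rt; aqueous work-up
Reagents that add atoms: none
Why: Hydride reduction of a carboxylic acid with LiAlH4 also works for α-quaternary acids and leaves the ketal, the diene and both stereocentres untouched.

Step 9
Reactants: 14 neopentyl alcohol
Product: 15 (1S,6S)-1,3,5-trimethyl-6-[(E)-1-(2-methyl-1,3-dioxolan-2-yl)prop-1-en-2-yl]cyclohexa-2,4-diene-1-carbaldehyde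
Conditions: Dess–Martin periodinane, pyridine, CH2Cl2, 0 °C to rt
Reagents that add atoms: none
Why: Dess–Martin oxidation buffered with pyridine converts hindered primary alcohols to aldehydes at or below room temperature, which protects the ketal and avoids thermal formyl migration around the cyclohexadiene.

Step 10
Reactants: 15 dienyl carbaldehyde; 16 methyl 2-methyl-3-oxopentanoate
Product: 18 methyl 5-hydroxy-2,4-dimethyl-3-oxo-5-{(1S,6S)-1,3,5-trimethyl-6-[(E)-1-(2-methyl-1,3-dioxolan-2-yl)prop-1-en-2-yl]cyclohexa-2,4-dien-1-yl}pentanoate (diastereomer mixture at the three chain centres), via dilithium dianion 17 (not isolated)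
Conditions: 16, LiN(iPr)2 (2.1 equiv per 16), THF, −78 to 0 °C; then 15, −78 °C; AcOH
Reagents that add atoms: lithium diisopropylamide [Li+].CC(C)[N-]C(C)C (lithium in 17 only)
Why: The γ-selective aldol addition of a β-keto ester dianion works well with a non-enolisable aldehyde, and the three new chain stereocentres need no control because the next two steps make them planar.

Step 11
Reactants: 18 aldol adduct
Product: 19 methyl 2,4-dimethyl-3,5-dioxo-5-{(1S,6S)-1,3,5-trimethyl-6-[(E)-1-(2-methyl-1,3-dioxolan-2-yl)prop-1-en-2-yl]cyclohexa-2,4-dien-1-yl}pentanoate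
Conditions: Dess–Martin periodinane, pyridine, CH2Cl2, 0 °C to rt
Reagents that add atoms: none
Why: Dess–Martin oxidation is the usual way from β-hydroxy ketones to 1,3-diketones in polypropionate pyrone work and tolerates a carbinol next to a quaternary carbon.

Step 12
Reactants: 19 3,5-dioxo ester
Product: 20 4-hydroxy-3,5-dimethyl-6-{(1S,6S)-1,3,5-trimethyl-6-[(E)-1-(2-methyl-1,3-dioxolan-2-yl)prop-1-en-2-yl]cyclohexa-2,4-dien-1-yl}-2H-pyran-2-one
Conditions: DBU, toluene, rt to 60 °C
Reagents that add atoms: none
Why: In this base-induced enol lactonisation of a 3,5-dioxo ester the enolate oxygen of the C1-bound ketone displaces methoxide to close the pyranone, and H6 is not acidic enough for DBU as long as C9 stays ketalised.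

Step 13
Reactants: 20 4-hydroxy-2-pyranone
Product: 21 2-methoxy-3,5-dimethyl-6-{(1S,6S)-1,3,5-trimethyl-6-[(E)-1-(2-methyl-1,3-dioxolan-2-yl)prop-1-en-2-yl]cyclohexa-2,4-dien-1-yl}-4H-pyran-4-one
Conditions: MeOTf (1.2 equiv), CH2Cl2, 0 °C to rt; basic aqueous work-up
Reagents that add atoms: methyl trifluoromethanesulfonate COS(=O)(=O)C(F)(F)F
Why: Base-free O-methylation with a hard methylating agent attacks the lactone carbonyl oxygen and gives, after loss of a proton, the 2-methoxy-4-pyranone rather than the 4-methoxy-2-pyranone, and any ketal lost to the acid formed only anticipates the last step.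

Step 14
Reactants: 21 ketal of the target
Product: 22 2-methoxy-3,5-dimethyl-6-{(1S,6S)-1,3,5-trimethyl-6-[(E)-4-oxopent-2-en-2-yl]cyclohexa-2,4-dien-1-yl}-4H-pyran-4-one (CNP0353320.2)
Conditions: PPTS (cat.), acetone/H2O, rt to 40 °C
Reagents that add atoms: water O
Why: Acid-catalysed hydrolysis of an allylic ketal needs only a weak acid, which leaves the methoxypyranone and C6 alone and releases the enone in its more stable E form.

**Compound list**
1 | 3,5-dimethylbenzoic acid | Cc1cc(C)cc(C(=O)O)c1 | starting material
2 | dilithium (3,5-dimethylcyclohexa-2,5-dien-1-ylidene)methanediolate | [Li+].[Li+].CC1=CC(=C([O-])[O-])C=C(C)C1 | intermediate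
3 | 1,3,5-trimethylcyclohexa-2,5-diene-1-carboxylic acid | CC1=CC(C)(C(=O)O)C=C(C)C1 | intermediate
4 | but-3-yn-2-one | CC(=O)C#C | starting material
5 | 2-ethynyl-2-methyl-1,3-dioxolane | C#CC1(C)OCCO1 | intermediate
6 | lithium (2-methyl-1,3-dioxolan-2-yl)acetylide | [Li+].[C-]#CC1(C)OCCO1 | intermediate
7 | 3-(2-methyl-1,3-dioxolan-2-yl)prop-2-yn-1-ol | OCC#CC1(C)OCCO1 | intermediate
8 | (E)-3-(2-methyl-1,3-dioxolan-2-yl)-2-(tributylstannyl)prop-2-en-1-ol | OC/C(=C\C1(C)OCCO1)[Sn](CCCC)(CCCC)CCCC | intermediate
9 | (E)-2-iodo-3-(2-methyl-1,3-dioxolan-2-yl)prop-2-en-1-ol | OC/C(I)=C\C1(C)OCCO1 | intermediate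
10 | (E)-2-iodo-3-(2-methyl-1,3-dioxolan-2-yl)allyl 1,3,5-trimethylcyclohexa-2,5-diene-1-carboxylate | CC1(C(=O)OC/C(I)=C\C2(C)OCCO2)C=C(C)CC(C)=C1 | intermediate
11 | (4Z,4aS,8aS)-5,7,8a-trimethyl-4-[(2-methyl-1,3-dioxolan-2-yl)methylidene]-3,4,4a,8a-tetrahydro-1H-isochromen-1-one | O=C1OC/C(=C\C2(C)OCCO2)[C@@H]3C(C)=CC(C)=C[C@]13C | intermediate
12 | phenylsilyl (1S,6S)-1,3,5-trimethyl-6-[(E)-1-(2-methyl-1,3-dioxolan-2-yl)prop-1-en-2-yl]cyclohexa-2,4-diene-1-carboxylate | O=C(O[SiH2]c1ccccc1)[C@@]2(C)C=C(C)C=C(C)[C@H]2/C(C)=C/C3(C)OCCO3 | intermediate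
13 | (1S,6S)-1,3,5-trimethyl-6-[(E)-1-(2-methyl-1,3-dioxolan-2-yl)prop-1-en-2-yl]cyclohexa-2,4-diene-1-carboxylic acid | OC(=O)[C@@]1(C)C=C(C)C=C(C)[C@H]1/C(C)=C/C2(C)OCCO2 | intermediate
14 | {(1S,6S)-1,3,5-trimethyl-6-[(E)-1-(2-methyl-1,3-dioxolan-2-yl)prop-1-en-2-yl]cyclohexa-2,4-dien-1-yl}methanol | OC[C@@]1(C)C=C(C)C=C(C)[C@H]1/C(C)=C/C2(C)OCCO2 | intermediate
15 | (1S,6S)-1,3,5-trimethyl-6-[(E)-1-(2-methyl-1,3-dioxolan-2-yl)prop-1-en-2-yl]cyclohexa-2,4-diene-1-carbaldehyde | O=C[C@@]1(C)C=C(C)C=C(C)[C@H]1/C(C)=C/C2(C)OCCO2 | intermediate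
16 | methyl 2-methyl-3-oxopentanoate | CCC(=O)C(C)C(=O)OC | starting material
17 | dilithium dianion of methyl 2-methyl-3-oxopentanoate (bis-enolate) | [Li+].[Li+].CC=C([O-])C(C)=C([O-])OC | intermediate
18 | methyl 5-hydroxy-2,4-dimethyl-3-oxo-5-{(1S,6S)-1,3,5-trimethyl-6-[(E)-1-(2-methyl-1,3-dioxolan-2-yl)prop-1-en-2-yl]cyclohexa-2,4-dien-1-yl}pentanoate (chain centres undefined) | COC(=O)C(C)C(=O)C(C)C(O)[C@@]1(C)C=C(C)C=C(C)[C@H]1/C(C)=C/C2(C)OCCO2 | intermediate
19 | methyl 2,4-dimethyl-3,5-dioxo-5-{(1S,6S)-1,3,5-trimethyl-6-[(E)-1-(2-methyl-1,3-dioxolan-2-yl)prop-1-en-2-yl]cyclohexa-2,4-dien-1-yl}pentanoate | COC(=O)C(C)C(=O)C(C)C(=O)[C@@]1(C)C=C(C)C=C(C)[C@H]1/C(C)=C/C2(C)OCCO2 | intermediate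
20 | 4-hydroxy-3,5-dimethyl-6-{(1S,6S)-1,3,5-trimethyl-6-[(E)-1-(2-methyl-1,3-dioxolan-2-yl)prop-1-en-2-yl]cyclohexa-2,4-dien-1-yl}-2H-pyran-2-one | O=c1oc([C@@]2(C)C=C(C)C=C(C)[C@H]2/C(C)=C/C3(C)OCCO3)c(C)c(O)c1C | intermediate
21 | 2-methoxy-3,5-dimethyl-6-{(1S,6S)-1,3,5-trimethyl-6-[(E)-1-(2-methyl-1,3-dioxolan-2-yl)prop-1-en-2-yl]cyclohexa-2,4-dien-1-yl}-4H-pyran-4-one | COc1oc([C@@]2(C)C=C(C)C=C(C)[C@H]2/C(C)=C/C3(C)OCCO3)c(C)c(=O)c1C | intermediate
22 | 2-methoxy-3,5-dimethyl-6-{(1S,6S)-1,3,5-trimethyl-6-[(E)-4-oxopent-2-en-2-yl]cyclohexa-2,4-dien-1-yl}-4H-pyran-4-one | COc1oc([C@@]2(C)C=C(C)C=C(C)[C@H]2/C(C)=C/C(C)=O)c(C)c(=O)c1C | target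

**Step count**
Total: 14 steps. Longest linear sequence: 13 steps (4 to 22, steps 2 to 14).

**Steps most likely to fail**

Step 6. The chelated cationic alkenylpalladium must react from the minor s-cis ester rotamer and must form a tertiary carbon–palladium bond. Insertion may therefore be so slow that reductive loss of iodine or ionisation of the allylic ester takes over. The ligand may also discriminate poorly between the two alkenes through a tether that contains an ester. The fallback sets out from 10 and gives up catalyst control. Cyclisation under phosphine-free, chloride-promoted Heck conditions (Pd(OAc)2, Bu4NCl, KOAc, DMF, 80 °C) uses a far less crowded palladium centre. The tether still enforces the cis fusion, so this should give 11 together with its mirror image, the (4Z,4aR,8aR)-lactone F1. Preparative chromatography on a chiral stationary phase separates the two, and the route is rejoined at 11. The absolute configuration then comes from resolution.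

Step 7. Several things can go wrong at the π-allyl stage:
- hydride transfer to the wrong allyl terminus;
- drift of the C7=C8 geometry;
- loss of H6 to give a triene;
- sluggish ionisation of the trisubstituted allylic system.

The fallback sets out from 11 and avoids π-allyl intermediates altogether. LiAlH4 in THF opens the lactone to the (Z)-diol F2. Corey–Kim chlorination without added base (NCS, Me2S, CH2Cl2, −20 to 0 °C) converts only allylic alcohols and should give the allylic chloride F3 with the neopentyl hydroxyl left free. LiBHEt3 (THF, −78 to 0 °C) then displaces chloride in a direct SN2 reaction. The product is 14, so step 8 is skipped.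

Step 4. The inductive pull of the two ketal oxygens may compete with the steric bias and direct tin to C8, which would erode the regioselectivity of the hydrostannation. The fallback sets out from 7 and relies on steric control alone. Silylation (TBSCl, imidazole, DMF) gives the propargylic silyl ether F4. Hydrozirconation with a slight excess of Cp2Zr(H)Cl (THF, rt) is a syn addition that equilibrates to the less hindered position and should place zirconium next to the CH2O group, giving the alkenylzirconocene chloride F5. Iodine converts this with retention to the iodoalkenyl silyl ether F6, and Bu4NF in THF releases 9.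

**Further compounds**
F1 | step 6 | (4Z,4aR,8aR)-5,7,8a-trimethyl-4-[(2-methyl-1,3-dioxolan-2-yl)methylidene]-3,4,4a,8a-tetrahydro-1H-isochromen-1-one (enantiomer of 11) | O=C1OC/C(=C\C2(C)OCCO2)[C@H]3C(C)=CC(C)=C[C@@]13C
F2 | step 7 | (Z)-2-[(1S,6S)-6-(hydroxymethyl)-2,4,6-trimethylcyclohexa-2,4-dien-1-yl]-3-(2-methyl-1,3-dioxolan-2-yl)prop-2-en-1-ol | OC[C@@]1(C)C=C(C)C=C(C)[C@H]1/C(CO)=C/C2(C)OCCO2
F3 | step 7 | {(1S,6R)-6-[(Z)-3-chloro-1-(2-methyl-1,3-dioxolan-2-yl)prop-1-en-2-yl]-1,3,5-trimethylcyclohexa-2,4-dien-1-yl}methanol | OC[C@@]1(C)C=C(C)C=C(C)[C@H]1/C(CCl)=C/C2(C)OCCO2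
F4 | step 4 | tert-butyldimethyl{[3-(2-methyl-1,3-dioxolan-2-yl)prop-2-yn-1-yl]oxy}silane | CC(C)(C)[Si](C)(C)OCC#CC1(C)OCCO1
F5 | step 4 | chlorobis(cyclopentadienyl){(E)-3-(tert-butyldimethylsilyloxy)-1-(2-methyl-1,3-dioxolan-2-yl)prop-1-en-2-yl}zirconium | [CH-]1C=CC=C1.[CH-]1C=CC=C1.[Cl-].[Zr+4].CC(C)(C)[Si](C)(C)OC/[C-]=C\C1(C)OCCO1
F6 | step 4 | tert-butyl{[(E)-2-iodo-3-(2-methyl-1,3-dioxolan-2-yl)allyl]oxy}dimethylsilane | CC(C)(C)[Si](C)(C)OC/C(I)=C\C1(C)OCCO1
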